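We decide to judge this flask, the epsilon run carried on to 8.0 d, by the rate of J, and to read that rate as a gauge of Q.

common to all: L 0.17 M; G 0.17 M
- epsilon: Q 0.374 M; temperature 90 °C; the very flask that is asked about, followed so far
- beta: Q 0.19 M; temperature 96 °C; run made earlier
- flask: Q 0.374 M; temperature 90 °C; time 8.0 d

epsilon run (percent of the L and G together charged)

| time / d | J / % | L / % |
|---|---|---|
| 1.25 | 6.0 | 35.0 |
| 2.50 | 7.0 | 35.0 |
| 4.00 | 8.7 | 34.6 |
| 5.00 | 8.6 | 35.2 |

beta run (percent of the L and G together charged)

| time / h | J / % | L / % |
|---|---|---|
| 6.00 | 2.4 | 39.0 |
| 15.0 | 4.1 | 36.5 |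
| 30.0 | 5.2 | 36.6 |
| 50.0 | 6.0 | 36.6 |

(standard deviation of a reading: 0.3 percentage points)

- Q is single-handed; L and G are mirror images of each other, charged as a racemate, each of them at the stated concentration
- J that was removed still counts
- the numbers in the tables scatter by 0.3 percentage points (one standard deviation)
- additions bring no volume worth counting
- the handed part of Q does not stay in what it makes, so the products of the two hands are mirror images too

- south: at 8.0 d take out 90 % of the J then present, then wait 8.0 d
- south-east: at 8.0 d add Q, 50.0 % of the amount charged, then wait 8.0 d
- north-east: change nothing and wait 8.0 d more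
- north-west: at 8.0 d raise the temperature by 25 K, then wait 8.0 d

- J, in percent of the L and G together first charged, at 8.0 d
- the remedy with the largest gain of J, or "none" below 2 percentage points (south / south-east / north-east / north-west / none)
- J present, with what was taken out counted in, in percent of the L and G together first charged, after south-east
- J present, with what was taken out counted in, in percent of the L and G together first charged, after north-east

In epsilon L stays near 35.2 %, so we take J to form pseudo-first-order in Q, with its rate following the concentration of Q. If one Q goes per J, J has used 7.82 % of the charged Q at 5.00 d, yet J has slowed strongly. We read this as Q destroying itself in a second-order loss: Q then falls as one over time, and J climbs on a straight line against the logarithm of time. We call the slope of that line the log slope s, the points of J gained per e-fold of time: 1.9 percentage points in epsilon and 1.7 points in beta, which has 0.19 M of Q and stands at 96 °C; both slopes are readings and carry the scatter of the readings.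

Now we turn the question round. For waiting to pay, s would have to reach 2.9 points, but at the epsilon value waiting brings 1.3 points. For south to pay, J would have to push back, which our reading does not contain. Our own reckoning extends the line to 9.48 % at 8.0 d. We let the added Q act as a fresh flask with half the charge, which gives 8.2 points, so 17.7 % in all, and south-east is our choice.

The forecast says 9.2 %, 11.5 % after south-east, 9.6 % after waiting, and chooses south, which differs from our choice: “Removing J pulls the pool and L forward again, which should be the largest gain”.

The flask gives 9.19 %, 15.7 % after south-east and 9.88 % after waiting. South-east gains 6.5 points, more than south with 0.7 points or north-west with 1 point.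

    L ⇌ D (K = 0.580, k = 1.00 × 10⁻⁵ s⁻¹, Ea = 130 kJ mol⁻¹, ΔH = −22.0 kJ mol⁻¹)
    G ⇌ D (K = 0.580, k = 1.00 × 10⁻⁵ s⁻¹, Ea = 130 kJ mol⁻¹, ΔH = −22.0 kJ mol⁻¹)
    Q + L → J (k = 1.30 × 10⁻⁵ M⁻¹ s⁻¹, Ea = 97.0 kJ mol⁻¹)
    2 Q → X (k = 9.20 × 10⁻⁵ M⁻¹ s⁻¹, Ea = 96.0 kJ mol⁻¹)
    Q + G → Z (k = 1.40 × 10⁻⁷ M⁻¹ s⁻¹, Ea = 93.0 kJ mol⁻¹)
    (constants at 90 °C)

At 8.00 d the flask still has free 1.13 % of its charged Q and 70.0 % of its charged L. The depletion of Q, with the passing of two Q into X as part of it, holds J down: at that time the run without that step stands at 53.8 % of J, and the run with Q held stands at 64.7 %. Waiting gained 0.7 points against the slope's 1.3 points, and the dose gained 6.5 points against 8.2 points. For a neighbouring flask with 1.5 M of Q, the slope puts 2.6 points on top of 9.19 %, making 11.8 %, and that flask holds 12.8 %.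

(The data are calculated with constants of no real substance; the scatter is artificial.)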